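The ratio to follow in this flask is target over target plus isomer of the product, the two forms in which substrate has taken up partner.

substrate 0.050 M; solid reagent 0.0300 M; catalyst 8.5 mM; time 20 min

    target + catalyst ⇌ isomer of the product + catalyst, rate k1*[catalyst]*[target] forward; the back reaction follows from the equilibrium constant (k1 = 17 M⁻¹ min⁻¹)
    substrate + partner ⇌ target (K2 = 9.3 M⁻¹, k2 = 5.2 M⁻¹ min⁻¹)
    substrate + partner ⇌ isomer of the product (K3 = 54 M⁻¹, k3 = 2.6 M⁻¹ min⁻¹)
    solid reagent ⇌ partner, rate k4*(cs4 - [partner]) while solid is left; crystals form when [partner] > cs4 (cs4 = 39 mM, k4 = 0.12 min⁻¹)

- solid reagent is a solid; its amount is given per volume of the solution
- at the start none of the solid reagent is in solution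
- run time (flask): 20 min

1. the target standing at 20 min, as a percentage of the substrate charged
2. the change that raises the amount of target at 20 min, in percent of the substrate charged most ("none" if none brings more than 2 percentage points) (noon / autumn / summer / none)
3. amount of target at 20 min, in percent of the substrate charged, after autumn

- noon: doubling the solubility in step 4, all else as stated
- autumn: doubling the dissolution coefficient of step 4, all else as stated
- summer: doubling the amount of catalyst, all else as stated

Solid reagent dissolves to partner, partner joins substrate to make either form, and catalyst turns one form into the other. Both joining steps see the same substrate and partner, so target's share of what is newly bound starts at 0.667. At equilibrium the ratio is 0.147, lower than that. This resting share, target over both bound forms at equilibrium, marks the passage from kinetic to thermodynamic control.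

The first way takes the flask as at rest. The solid charge of 0.0300 M stands below the solubility, so it can dissolve entirely, supplying 0.600 equivalents. The bound fraction of substrate, divided by the unbound fraction and by the free partner, both counted against the substrate charge, then equals 3.17. This gives a bound fraction of 0.394, and with the resting share, target at 5.79%.

The second way runs a clock. Catalyst relaxes the share with a half-life of 4.09 min, so 20 min holds 4.89 half-lives. Started from 0.667 at zero, the share reaches 0.164, which puts target at 6.49%.

The two part by 0.69 percentage points. The first cheats by stopping the clock, the second by starting it at zero, although dissolving needs at least 6.41 min. The reckoning commits to about 6.14%. Noon, autumn and summer enter neither the resting share nor the bound fraction, so the first way stays at 5.79%. Noon and autumn do not enter the clock's half-life either, so the reckoning keeps about 6.14% after autumn. Summer shortens that half-life to 2.04 min, which brings the second way towards the first. The gap is less than 2 points, so the reckoning says none.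

The forecast gave 5.9%, none and 5.6%, on the ground that “Faster or more soluble feed only brings that peak forward and more catalyst drains the target faster”.

The flask gives 6.20%, none and, after autumn, 6.06%; noon, autumn and summer move target by −0.16 points, −0.15 points and −0.26 points.

At 20.0 min the share read in this flask is 0.162, still above the resting share. The neighbour flask with 0.075 M of solid reagent reads 0.192 at that time, with 28.2% of its solid undissolved. At 200 min this flask reads 0.147, with substrate at 60.6% and isomer of the product at 33.6%. Ten times the time takes target from 6.20% to 5.79%, a fall of 0.41 points.

The numbers are those of an exercise.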